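## Structural features

The target is a 4-arylflavan-3-ol: ring A is fused to the pyran ring C, which carries a 4-hydroxyphenyl group (ring B) on C2, a hydroxyl on C3 and a resorcinol ring D on C4; the second ortho position of ring D is linked through an (E)-ethene bridge to a catechol ring E. C2, C3 and C4 are contiguous stereocentres of configuration (2R,3S,4S). Re-deriving the descriptors from the SMILES string confirms 2,3-trans and 3,4-trans, so all three substituents are equatorial on the half-chair of ring C. Fragile elements are the seven free hydroxyls (six phenolic, including an air- and base-sensitive catechol), the stilbene, the doubly benzylic C4–H, and the C2–O1 bond, a benzylic ether para to the ring B oxygen that can ionise with loss of the C2 configuration. The real difficulty is C4: a doubly benzylic carbon that must be joined, with control of absolute and relative configuration, to a ring D substituted at both ortho positions. A second difficulty is timing, since neither the electron-rich stilbene nor the free phenols tolerate cation chemistry at C4. The key step exploits the fact that C4 is benzylic to ring D, bonded to C4a of ring A and trans to the C3 oxygen: this is the pattern left when an arene opens a trans-epoxide at its benzylic carbon from the rear, and the O1–C2 ether is the tether that makes the opening intramolecular. The bromine kept on ring D until late marks the site of the styryl arm and keeps ring E out of the acid-mediated step.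

## Logic of the disconnections

20 ⇒ 19 ⇒ 18. Only oxygen–protecting-group bonds are cut: three aryl O–Si bonds (20 to 19), then three aryl O–acyl bonds (19 to 18). The phenols, above all the catechol, are uncovered last because they tolerate neither palladium with base and heat nor the Lewis acid of the ring closure. The gain is a lipophilic, air-stable 18. The demand is that neither deprotection be basic or oxidising, so the esters are removed reductively and the silyl ethers with buffered fluoride.

18 ⇒ 14 + 17. The bond between C6' of ring D and the bridging alkene carbon is cut. This takes ring E and the stilbene out of everything that precedes and leaves a bromine as a silent marker. The forward step must couple an aryl bromide with a bulky ortho substituent, give the (E)-alkene and leave the free C3 hydroxyl alone.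

14 ⇒ 13 (key disconnection). The C4–C4a bond is cut, which opens ring C and turns C3–O and C4 into a trans-epoxide tethered through O1–C2 to ring A. Rear-side attack of ring A on the benzylic epoxide carbon then creates the bond, the ring and the C4 stereocentre at once, and the tether forces bond formation ortho to O1, which an intermolecular arylation would not select. All three stereocentres of 14 are thereby encoded in an acyclic erythro epoxy ether. The forward step needs the epoxide to open at the benzylic carbon without a free cation, ring A to attack para to its silyloxy group, and the C2–O1 benzylic ether to survive acid. For the last reason ring B is carried in 13 as a pivalate and not as a silyl ether, which would make C2–O1 a labile, PMB-like linkage; ring D is acylated as well.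

13 ⇒ 11 + 12. The aryl C–O bond between O1 and C8a is cut, so the carbinol C–O bond and the C2 configuration stay untouched. Ring A is split off as a simple boronic acid and the problem is reduced to an epoxy alcohol. The forward O-arylation of a hindered secondary alcohol must run without strong base, since an alkoxide next to the epoxide would undergo Payne rearrangement and would take acyl groups from the aryl pivalates.

11 ⇒ 10. Both C–O bonds of the oxirane are cut. A hydroxyl-directed, reagent-controlled epoxidation can resolve the carbinol centre and set both epoxide centres in one step, so a single chiral reagent supplies all stereochemical information of the route. The price is that at most half of racemic 10 is used, and the epoxidation must work on a twisted, electron-poor styrene.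

10 ⇒ 9 ⇒ 4 + 8. The carbinol C–H bond is cut back to the ketone, then the Cα=Cβ bond of the enone. This divides the skeleton into 4 (ring D with the future C4) and 8 (ring B with the future C2 and C3). The olefination must give the (E)-alkene and, like the reduction, must not touch three aryl esters, which excludes hydroxide- or alkoxide-mediated aldol chemistry.

4 ⇒ 3 ⇒ 1. The two O–acyl bonds and then the ring–CHO bond are cut. The formyl group has to enter between a hydroxyl and the bromine, para to the other hydroxyl; this is the position a 5-substituted resorcinol offers to an electrophile.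

8 ⇒ 6 ⇒ 5. The C=P bond is traced back to the C–Br bond of a phenacyl bromide, and the O–acyl bond is cut. The ylide must be formed with a base mild enough to spare the aryl ester.

17 ⇒ 16 ⇒ 15. The terminal C=C bond and two O–Si bonds are cut, which leads to a commercial aldehyde. Silyl ethers are chosen here so that ring E is unmasked in the final fluoride step together with ring A.

## Other disconnections considered

Alternative 1: The cut is one C–C bond of ring D, between the carbon attached to C4 and the carbon that carries the styryl arm, which unfolds ring D into the triketone A2. In the forward step the C4-bound methylene of A2 would add to the cinnamoyl carbonyl, and dehydration with enolisation would give the resorcinol A1.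
- In its favour: ring D would arise in one event with both hydroxyls free and the styryl arm and ring E already in place. There is no aryl halide and no palladium, and the congested C4–aryl bond never has to be made.
- Against it: the required nucleophile is the least acidic α-carbon of A2, activated by one carbonyl and branched. The two doubly activated methylenes, closure through enol oxygen, Claisen-type C-acylation and Michael closure onto the enone all compete, with no enzyme to select among them.
- Structure: the chosen plan builds ring C on finished aromatic rings; this plan builds ring D on a finished ring C. The three stereocentres would therefore have to be set beforehand on a C4-homologated flavan, so the stereochemical problem is displaced, not solved.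
- Mechanism: a stereospecific epoxide opening with predictable regiochemistry is set against a chemoselectivity problem among several cyclisation modes.
- Step economy: after its key step this plan needs only one desilylation and is the better of the two there. Before the key step, the assembly of A2 by polyanion acylations is expected to be clearly longer.
- Equal or better: endgame length, absence of palladium, and avoidance of a hindered C4–aryl bond formation.

Alternative 2: The cut is the C2–C3 bond of ring C (formally also the ester C=O), which leads to the aryl ester A4 with a vinyl group on C4. In the forward step a Tebbe methylenation would convert the ester into an enol ether, and ring-closing metathesis with the vinyl group would give the 4H-chromene A3.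
- In its favour: the only stereocentre at the key step is C4, which one catalytic asymmetric step could set. C2 and C3 would then follow by hydroboration–oxidation of the enol ether anti to the C4 aryl; syn addition gives 2,3-trans and 3,4-trans. No resolution is needed and ring B enters by a plain esterification.
- Against it: a titanium alkylidene in excess would have to form a trisubstituted, aryl-substituted enol ether next to a very crowded C4. The doubly benzylic, allylic C4–H of A4 and A3 invites alkene migration with loss of the stereocentre and hydride loss with aromatisation of the pyran ring. The facial selectivity of the hydroboration rests on substrate control alone.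
- Structure: this plan makes C2–C3 and sets no stereocentre in its key step, whereas the chosen plan makes C4–C4a and sets C4.
- Mechanism: organometallic and sensitive, against acid-catalysed and stereospecific.
- Step economy: two operations (ring closure, then hydroboration–oxidation) do what step 9 does in one; overall the count is expected to be similar.
- Equal or better: material throughput (no discarded enantiomer) and the ring B attachment are better; the bromide, the Heck reaction and the deprotection are the same in both plans.

Alternative 3: The cuts are C3–C4 and O1–C2, which divide ring C into the carbinol A6 (rings A and D) and the (E)-styrylboronate A7 (ring B). In the forward step the ortho-quinone methide A8, generated from A6, would add to A7 in a [4+2] cycloaddition to give the 3-boryl chroman A5. Oxidation of the C–B bond with retention would then give the C3 hydroxyl.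
- In its favour: two bonds, ring C and the relative configuration of all three stereocentres would be made in one step. The (E)-geometry of A7 gives 2,3-trans and an endo orientation of ring B gives 2,4-cis, hence the all-trans isomer.
- Against it: the absolute configuration would have to come from a chiral catalyst acting on a methide carbon that bears a di-ortho-substituted aryl group. The alkene of A7 is made less electron-rich by boron, while the cycloaddition wants an electron-rich partner. Self-condensation of A8 and a stepwise cationic pathway that erodes the endo preference are further concerns.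
- Structure: the most convergent of the four plans.
- Mechanism: relative configuration comes from a cycloaddition, which is comparably predictable to the epoxide opening. Absolute configuration is less secure than with the reagent-controlled epoxidation of the chosen plan.
- Step economy: better than the chosen plan (fewer steps, no copper-mediated etherification).
- Equal or better: convergence and step count are better; the bromide, the Heck reaction and the deprotection are equal.

Key step: step 9

Remark: 5 and 12 are taken as articles of commerce; ring locants follow the flavan skeleton and primed locants refer to ring D.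

## Steps

Step 1
Reactants: 1 5-bromoresorcinol
Product: 3 2-bromo-4,6-dihydroxybenzaldehyde, via aryl iminium chloride 2 (not isolated)
Conditions: POCl3, DMF, MeCN, 0 °C to rt; then H2O, 50 °C
Reagents that add atoms: N,N-dimethylformamide, CN(C)C=O (formyl carbon); water, O (carbonyl oxygen)
Why: Vilsmeier–Haack formylation; the chloroiminium ion should attack the carbon para to one hydroxyl and ortho to the other (next to bromine), the site that 5-substituted resorcinols use, and water hydrolyses iminium salt 2 to the aldehyde.

Step 2
Reactants: 3 2-bromo-4,6-dihydroxybenzaldehyde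
Product: 4 2-bromo-4,6-bis(pivaloyloxy)benzaldehyde
Conditions: t-BuCOCl, Et3N, DMAP (cat.), CH2Cl2, 0 °C to rt
Reagents that add atoms: pivaloyl chloride, CC(C)(C)C(Cl)=O
Why: DMAP-catalysed acylation of both phenols; the pivalates make ring D electron-poor so that the later benzylic epoxide is isolable, and their bulk shields them in steps 4 to 8.

Step 3
Reactants: 5 2-bromo-1-(4-hydroxyphenyl)ethan-1-one
Product: 6 4-(2-bromoacetyl)phenyl pivalate
Conditions: t-BuCOCl, i-Pr2NEt, CH2Cl2, 0 °C
Reagents that add atoms: pivaloyl chloride, CC(C)(C)C(Cl)=O
Why: Phenol O-acylation with a hindered amine that does not quaternise with the bromoketone; the ring B pivalate weakens the para oxygen as a donor so that the benzylic C–O bonds made later at the future C2 do not ionise.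

Step 4
Reactants: 6 4-(2-bromoacetyl)phenyl pivalate
Product: 8 4-[2-(triphenyl-λ5-phosphanylidene)acetyl]phenyl pivalate, via phosphonium bromide 7 (not isolated)
Conditions: PPh3, CH2Cl2, rt; then aq. Na2CO3, rt
Reagents that add atoms: triphenylphosphine, c1ccc(cc1)P(c1ccccc1)c1ccccc1
Why: SN2 alkylation of the phosphine by the phenacyl bromide, then deprotonation of the acidic phosphonium salt by carbonate gives the stabilised keto ylide (Wittig reagent formation); the mild base spares the aryl ester.

Step 5
Reactants: 4 2-bromo-4,6-bis(pivaloyloxy)benzaldehyde; 8 4-[2-(triphenyl-λ5-phosphanylidene)acetyl]phenyl pivalate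
Product: 9 (E)-3-[2-bromo-4,6-bis(pivaloyloxy)phenyl]-1-[4-(pivaloyloxy)phenyl]prop-2-en-1-one
Conditions: toluene, 100 °C
Reagents that add atoms: none
Why: Wittig olefination with a stabilised ylide under neutral conditions, which should give the (E)-enone and leave the three aryl pivalates untouched.

Step 6
Reactants: 9 (E)-3-[2-bromo-4,6-bis(pivaloyloxy)phenyl]-1-[4-(pivaloyloxy)phenyl]prop-2-en-1-one
Product: 10 racemic (E)-3-[2-bromo-4,6-bis(pivaloyloxy)phenyl]-1-[4-(pivaloyloxy)phenyl]prop-2-en-1-ol
Conditions: NaBH4, CeCl3·7H2O, MeOH–THF, −40 °C
Reagents that add atoms: none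
Why: Luche reduction; the CeCl3-modified borohydride adds 1,2 to the enone and should give the racemic allylic alcohol, while the hindered aryl esters survive at low temperature.

Step 7
Reactants: 10 racemic (E)-3-[2-bromo-4,6-bis(pivaloyloxy)phenyl]-1-[4-(pivaloyloxy)phenyl]prop-2-en-1-ol
Product: 11 (R)-[(2R,3R)-3-(2-bromo-4,6-bis(pivaloyloxy)phenyl)oxiran-2-yl][4-(pivaloyloxy)phenyl]methanol (erythro)
Conditions: Ti(OiPr)4 (1 equiv), D-(−)-DIPT (1.2 equiv), t-BuOOH (0.6 equiv), 4 Å MS, CH2Cl2, −20 °C
Reagents that add atoms: tert-butyl hydroperoxide, CC(C)(C)OO
Why: Sharpless kinetic resolution by asymmetric epoxidation; with D-(−)-DIPT (the tartrate that converts cinnamyl alcohol into (2R,3R)-3-phenylglycidol) the (S)-carbinol should be epoxidised fast on the alkene face that gives the erythro trans-epoxy alcohol, which fixes the future C2 and C3 and, before its inversion, C4. The slow (R)-enantiomer of 10 remains, is separated and can be returned to 9 with MnO2.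

Step 8
Reactants: 11 (R)-[(2R,3R)-3-(2-bromo-4,6-bis(pivaloyloxy)phenyl)oxiran-2-yl][4-(pivaloyloxy)phenyl]methanol; 12 3-(tert-butyldimethylsilyloxy)phenylboronic acid
Product: 13 4-{(R)-[(2S,3R)-3-(2-bromo-4,6-bis(pivaloyloxy)phenyl)oxiran-2-yl][3-(tert-butyldimethylsilyloxy)phenoxy]methyl}phenyl pivalate (erythro; the oxirane C2 descriptor changes from 11 by priority only)
Conditions: Cu(OAc)2 (2 equiv), pyridine, 4 Å MS, CH2Cl2, dry air, rt
Reagents that add atoms: none
Why: Chan–Lam O-arylation; the copper-bound alkoxide and the aryl group from boron combine by reductive elimination, so the carbinol C–O bond is never broken and its configuration is retained. The weakly basic medium avoids Payne rearrangement and acyl transfer from the aryl pivalates.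

Step 9
Reactants: 13 4-{(R)-[(2S,3R)-3-(2-bromo-4,6-bis(pivaloyloxy)phenyl)oxiran-2-yl][3-(tert-butyldimethylsilyloxy)phenoxy]methyl}phenyl pivalate
Product: 14 (2R,3S,4S)-4-[2-bromo-4,6-bis(pivaloyloxy)phenyl]-7-(tert-butyldimethylsilyloxy)-2-[4-(pivaloyloxy)phenyl]chroman-3-ol
Conditions: BF3·OEt2 (0.2 equiv), CH2Cl2, −78 to −30 °C; aq. NaHCO3
Reagents that add atoms: none
Why: BF3 binds the epoxide oxygen and the ring A carbon para to the silyloxy group attacks the benzylic epoxide carbon (the future C4) from the side opposite the breaking C–O bond; the arenium ion then passes its proton to the alkoxide, which frees the C3 hydroxyl and returns the acid. The closest known reaction type is the intramolecular Friedel–Crafts epoxy-arene cyclisation of aryl 3-arylglycidyl ethers to trans-4-arylchroman-3-ols. Ring C closes in the 6-endo mode at the epoxide (both oxirane carbons become ring members), preferred over 5-exo attack at the future C3 because only the benzylic C–O bond is weakened by conjugation with ring D. C4 is the one new stereocentre and is controlled by inversion at the (R)-configured benzylic epoxide carbon, which gives (4S) with the ring D aryl trans to the C3 hydroxyl; C2 and C3 are carried over from 13 unchanged. The step needs site selectivity on ring A (para and not ortho to the silyloxy group), secured by the stronger para activation and by the bulk of the silyl group, which shields the carbon between the two oxygens. It also needs the epoxide to be activated in preference to the C2–O1 benzylic ether and to open without a free cation; both are secured by the acyloxy groups on rings B and D, which withdraw electron density from the two benzylic positions. If the opening nevertheless became loose, closure through the half-chair with the ring B aryl, the C3 oxygen and the ring D aryl all equatorial would lead to the same all-trans isomer.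

Step 10
Reactants: 15 3,4-dihydroxybenzaldehyde
Product: 16 3,4-bis(tert-butyldimethylsilyloxy)benzaldehyde
Conditions: t-BuMe2SiCl, imidazole, DMF, rt
Reagents that add atoms: tert-butyldimethylsilyl chloride, CC(C)(C)[Si](C)(C)Cl
Why: Imidazole-promoted silylation of both catechol hydroxyls.

Step 11
Reactants: 16 3,4-bis(tert-butyldimethylsilyloxy)benzaldehyde
Product: 17 3,4-bis(tert-butyldimethylsilyloxy)styrene
Conditions: Ph3PCH3Br, KOt-Bu, THF, 0 °C to rt
Reagents that add atoms: methyltriphenylphosphonium bromide, C[P+](c1ccccc1)(c1ccccc1)c1ccccc1.[Br-]
Why: Wittig methylenation of the aldehyde with the ylide generated in the flask; aryl silyl ethers tolerate the non-stabilised ylide at low temperature.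

Step 12
Reactants: 14 (2R,3S,4S)-4-[2-bromo-4,6-bis(pivaloyloxy)phenyl]-7-(tert-butyldimethylsilyloxy)-2-[4-(pivaloyloxy)phenyl]chroman-3-ol; 17 3,4-bis(tert-butyldimethylsilyloxy)styrene
Product: 18 (2R,3S,4S)-4-{2-[(E)-2-(3,4-bis(tert-butyldimethylsilyloxy)phenyl)ethenyl]-4,6-bis(pivaloyloxy)phenyl}-7-(tert-butyldimethylsilyloxy)-2-[4-(pivaloyloxy)phenyl]chroman-3-ol
Conditions: Pd2(dba)3 (2.5 mol %), [HP(t-Bu)3]BF4 (10 mol %), Cy2NMe, dioxane, 80 °C
Reagents that add atoms: none
Why: Mizoroki–Heck reaction; oxidative addition of the hindered aryl bromide to the zerovalent palladium–P(t-Bu)3 complex, syn insertion of the styrene at its terminal carbon and syn β-hydride elimination should give the (E)-stilbene. The amine base is too weak to induce aryl ether formation with the trans-disposed C3 hydroxyl, and no stereocentre is touched.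

Step 13
Reactants: 18 (2R,3S,4S)-4-{2-[(E)-2-(3,4-bis(tert-butyldimethylsilyloxy)phenyl)ethenyl]-4,6-bis(pivaloyloxy)phenyl}-7-(tert-butyldimethylsilyloxy)-2-[4-(pivaloyloxy)phenyl]chroman-3-ol
Product: 19 (2R,3S,4S)-4-{2-[(E)-2-(3,4-bis(tert-butyldimethylsilyloxy)phenyl)ethenyl]-4,6-dihydroxyphenyl}-7-(tert-butyldimethylsilyloxy)-2-(4-hydroxyphenyl)chroman-3-ol
Conditions: i-Bu2AlH (10 equiv), CH2Cl2, −78 to 0 °C; aq. potassium sodium tartrate
Reagents that add atoms: none
Why: Reductive cleavage of the three aryl pivalates by the aluminium hydride (ester reduction to neopentyl alcohol and aluminium phenoxides), which avoids basic hydrolysis; silyl ethers, stilbene and stereocentres are not affected.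

Step 14
Reactants: 19 (2R,3S,4S)-4-{2-[(E)-2-(3,4-bis(tert-butyldimethylsilyloxy)phenyl)ethenyl]-4,6-dihydroxyphenyl}-7-(tert-butyldimethylsilyloxy)-2-(4-hydroxyphenyl)chroman-3-ol
Product: 20 (2R,3S,4S)-4-{2-[(E)-2-(3,4-dihydroxyphenyl)ethenyl]-4,6-dihydroxyphenyl}-2-(4-hydroxyphenyl)chroman-3,7-diol (target)
Conditions: Bu4NF, AcOH, THF, 0 °C to rt, argon
Reagents that add atoms: none
Why: Fluoride-mediated cleavage of the three aryl silyl ethers, buffered with acetic acid so that the catechol and the C2 benzylic ether never meet free phenoxide in air.

## Compound list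

1 | 5-bromoresorcinol | Oc1cc(O)cc(Br)c1 | starting material
2 | [(2-bromo-4,6-dihydroxyphenyl)methylidene]dimethylammonium chloride | C[N+](C)=Cc1c(O)cc(O)cc1Br.[Cl-] | intermediate
3 | 2-bromo-4,6-dihydroxybenzaldehyde | O=Cc1c(O)cc(O)cc1Br | intermediate
4 | 2-bromo-4,6-bis(pivaloyloxy)benzaldehyde | O=Cc1c(OC(=O)C(C)(C)C)cc(OC(=O)C(C)(C)C)cc1Br | intermediate
5 | 2-bromo-1-(4-hydroxyphenyl)ethan-1-one | O=C(CBr)c1ccc(O)cc1 | starting material
6 | 4-(2-bromoacetyl)phenyl pivalate | O=C(CBr)c1ccc(OC(=O)C(C)(C)C)cc1 | intermediate
7 | {2-oxo-2-[4-(pivaloyloxy)phenyl]ethyl}triphenylphosphonium bromide | O=C(C[P+](c1ccccc1)(c1ccccc1)c1ccccc1)c1ccc(OC(=O)C(C)(C)C)cc1.[Br-] | intermediate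
8 | 4-[2-(triphenyl-λ5-phosphanylidene)acetyl]phenyl pivalate | O=C(C=P(c1ccccc1)(c1ccccc1)c1ccccc1)c1ccc(OC(=O)C(C)(C)C)cc1 | intermediate
9 | (E)-3-[2-bromo-4,6-bis(pivaloyloxy)phenyl]-1-[4-(pivaloyloxy)phenyl]prop-2-en-1-one | CC(C)(C)C(=O)Oc1ccc(C(=O)/C=C/c2c(OC(=O)C(C)(C)C)cc(OC(=O)C(C)(C)C)cc2Br)cc1 | intermediate
10 | racemic (E)-3-[2-bromo-4,6-bis(pivaloyloxy)phenyl]-1-[4-(pivaloyloxy)phenyl]prop-2-en-1-ol | CC(C)(C)C(=O)Oc1ccc(C(O)/C=C/c2c(OC(=O)C(C)(C)C)cc(OC(=O)C(C)(C)C)cc2Br)cc1 | intermediate
11 | (R)-[(2R,3R)-3-(2-bromo-4,6-bis(pivaloyloxy)phenyl)oxiran-2-yl][4-(pivaloyloxy)phenyl]methanol, erythro | CC(C)(C)C(=O)Oc1ccc([C@@H](O)[C@H]2O[C@@H]2c2c(OC(=O)C(C)(C)C)cc(OC(=O)C(C)(C)C)cc2Br)cc1 | intermediate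
12 | 3-(tert-butyldimethylsilyloxy)phenylboronic acid | CC(C)(C)[Si](C)(C)Oc1cccc(B(O)O)c1 | starting material
13 | 4-{(R)-[(2S,3R)-3-(2-bromo-4,6-bis(pivaloyloxy)phenyl)oxiran-2-yl][3-(tert-butyldimethylsilyloxy)phenoxy]methyl}phenyl pivalate, erythro | CC(C)(C)C(=O)Oc1ccc([C@@H](Oc2cccc(O[Si](C)(C)C(C)(C)C)c2)[C@H]2O[C@@H]2c2c(OC(=O)C(C)(C)C)cc(OC(=O)C(C)(C)C)cc2Br)cc1 | intermediate
14 | (2R,3S,4S)-4-[2-bromo-4,6-bis(pivaloyloxy)phenyl]-7-(tert-butyldimethylsilyloxy)-2-[4-(pivaloyloxy)phenyl]chroman-3-ol | CC(C)(C)C(=O)Oc1ccc([C@H]2Oc3cc(O[Si](C)(C)C(C)(C)C)ccc3[C@@H](c3c(OC(=O)C(C)(C)C)cc(OC(=O)C(C)(C)C)cc3Br)[C@@H]2O)cc1 | intermediate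
15 | 3,4-dihydroxybenzaldehyde | O=Cc1ccc(O)c(O)c1 | starting material
16 | 3,4-bis(tert-butyldimethylsilyloxy)benzaldehyde | O=Cc1ccc(O[Si](C)(C)C(C)(C)C)c(O[Si](C)(C)C(C)(C)C)c1 | intermediate
17 | 3,4-bis(tert-butyldimethylsilyloxy)styrene | C=Cc1ccc(O[Si](C)(C)C(C)(C)C)c(O[Si](C)(C)C(C)(C)C)c1 | intermediate
18 | (2R,3S,4S)-4-{2-[(E)-2-(3,4-bis(tert-butyldimethylsilyloxy)phenyl)ethenyl]-4,6-bis(pivaloyloxy)phenyl}-7-(tert-butyldimethylsilyloxy)-2-[4-(pivaloyloxy)phenyl]chroman-3-ol | CC(C)(C)C(=O)Oc1ccc([C@H]2Oc3cc(O[Si](C)(C)C(C)(C)C)ccc3[C@@H](c3c(OC(=O)C(C)(C)C)cc(OC(=O)C(C)(C)C)cc3/C=C/c3ccc(O[Si](C)(C)C(C)(C)C)c(O[Si](C)(C)C(C)(C)C)c3)[C@@H]2O)cc1 | intermediate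
19 | (2R,3S,4S)-4-{2-[(E)-2-(3,4-bis(tert-butyldimethylsilyloxy)phenyl)ethenyl]-4,6-dihydroxyphenyl}-7-(tert-butyldimethylsilyloxy)-2-(4-hydroxyphenyl)chroman-3-ol | Oc1ccc([C@H]2Oc3cc(O[Si](C)(C)C(C)(C)C)ccc3[C@@H](c3c(O)cc(O)cc3/C=C/c3ccc(O[Si](C)(C)C(C)(C)C)c(O[Si](C)(C)C(C)(C)C)c3)[C@@H]2O)cc1 | intermediate
20 | (2R,3S,4S)-4-{2-[(E)-2-(3,4-dihydroxyphenyl)ethenyl]-4,6-dihydroxyphenyl}-2-(4-hydroxyphenyl)chroman-3,7-diol | Oc1ccc([C@H]2Oc3cc(O)ccc3[C@@H](c3c(O)cc(O)cc3/C=C/c3ccc(O)c(O)c3)[C@@H]2O)cc1 | target

## Step count and least certain steps

Total number of steps: 14. Longest linear sequence: 10 steps (steps 1, 2, 5, 6, 7, 8, 9, 12, 13, 14; the branch through steps 3 and 4 is equally long).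

Step 9 (key step). The most likely failure is sluggish or diverted opening of an epoxide whose benzylic carbon sits on an electron-poor ring D substituted at both ortho positions. The diversions are a hydride shift of the activated epoxide (Meinwald rearrangement), participation of the ortho pivalate carbonyl at the benzylic carbon with loss of clean inversion, and acid-induced cleavage of the C2–O1 ether if the temperature has to be raised. The fallback changes the nucleophile and the mode of activation and sets out from 13. Buffered fluoride (Bu4NF, AcOH, THF, 0 °C) should remove only the aryl silyl ether and give the ring A phenol F1. In hexafluoroisopropanol, without Lewis acid, the free phenol should close ring C by para-alkylation to the 7-hydroxyflavan-3-ol F2, because its para carbon is the required C4a and is far more nucleophilic than that of the silyl ether. Selective silylation of the phenol (t-BuMe2SiCl, imidazole, 0 °C) returns to the route at 14.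

Step 8. Conversion of a hindered secondary alcohol in a Chan–Lam coupling may stay low, because protodeboronation and oxidative self-coupling of the boronic acid and copper-mediated oxidation of the benzylic carbinol compete. The fallback replaces the copper coupling by two Mitsunobu inversions and sets out from 11. Reaction with chloroacetic acid (PPh3, diisopropyl azodicarboxylate, toluene, 0 °C) should invert the carbinol carbon and give the threo chloroacetate F3. Ammonia in methanol at −20 °C should remove the chloroacetyl group in the presence of the hindered aryl pivalates and give the threo epoxy alcohol F4. A second Mitsunobu reaction with 3-(tert-butyldimethylsilyloxy)phenol (CC(C)(C)[Si](C)(C)Oc1cccc(O)c1) inverts the same carbon again and returns to the route at 13.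

Step 7. The epoxidation may be slow and poorly discriminating, because the alkene is twisted out of conjugation by the two ortho substituents and is electron-poor; the doubly activated allylic carbinol may also ionise on the Lewis-acidic titanium. The fallback separates the two tasks and sets out from 9. Corey–Bakshi–Shibata reduction with the (R)-oxazaborolidine and catecholborane (toluene, −40 °C) should give the (S)-allylic alcohol F5; the catalyst enantiomer is chosen on the assumption that the ring B aryl group acts as the larger substituent. A hydroxyl-directed epoxidation with VO(acac)2 and t-BuOOH (CH2Cl2, 0 °C), which does not depend on tartrate recognition, should then give 11 together with its threo isomer, to be removed by chromatography; the route is rejoined at 11.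

Step 12. Oxidative addition and alkene insertion at a bromide flanked by the bulky flavanyl group may be slow. Hydrodebromination, arylation at the internal alkene carbon and palladium-mediated oxidation of the C3 carbinol could then take over. The fallback replaces the Heck reaction by a cross-coupling with a preformed alkenyl–boron bond and sets out from 17. Cross-metathesis with vinylboronic acid pinacol ester (C=CB1OC(C)(C)C(C)(C)O1; second-generation Grubbs catalyst, CH2Cl2, 40 °C) should give the (E)-styrylboronate F6. Suzuki–Miyaura coupling of F6 with 14 (PdCl2(dppf), CsF, dioxane, 80 °C) should fix the (E)-geometry beforehand and returns to the route at 18.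

## Further compounds

F1 | step 9 | 4-{(R)-[(2S,3R)-3-(2-bromo-4,6-bis(pivaloyloxy)phenyl)oxiran-2-yl](3-hydroxyphenoxy)methyl}phenyl pivalate (ring A phenol) | CC(C)(C)C(=O)Oc1ccc([C@@H](Oc2cccc(O)c2)[C@H]2O[C@@H]2c2c(OC(=O)C(C)(C)C)cc(OC(=O)C(C)(C)C)cc2Br)cc1
F2 | step 9 | (2R,3S,4S)-4-[2-bromo-4,6-bis(pivaloyloxy)phenyl]-2-[4-(pivaloyloxy)phenyl]chroman-3,7-diol (7-hydroxyflavan-3-ol) | CC(C)(C)C(=O)Oc1ccc([C@H]2Oc3cc(O)ccc3[C@@H](c3c(OC(=O)C(C)(C)C)cc(OC(=O)C(C)(C)C)cc3Br)[C@@H]2O)cc1
F3 | step 8 | threo chloroacetate, 4-{(S)-(chloroacetoxy)[(2S,3R)-3-(2-bromo-4,6-bis(pivaloyloxy)phenyl)oxiran-2-yl]methyl}phenyl pivalate | CC(C)(C)C(=O)Oc1ccc([C@H](OC(=O)CCl)[C@H]2O[C@@H]2c2c(OC(=O)C(C)(C)C)cc(OC(=O)C(C)(C)C)cc2Br)cc1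
F4 | step 8 | threo epoxy alcohol, (S)-[(2R,3R)-3-(2-bromo-4,6-bis(pivaloyloxy)phenyl)oxiran-2-yl][4-(pivaloyloxy)phenyl]methanol | CC(C)(C)C(=O)Oc1ccc([C@H](O)[C@H]2O[C@@H]2c2c(OC(=O)C(C)(C)C)cc(OC(=O)C(C)(C)C)cc2Br)cc1
F5 | step 7 | (S,E)-3-[2-bromo-4,6-bis(pivaloyloxy)phenyl]-1-[4-(pivaloyloxy)phenyl]prop-2-en-1-ol | CC(C)(C)C(=O)Oc1ccc([C@@H](O)/C=C/c2c(OC(=O)C(C)(C)C)cc(OC(=O)C(C)(C)C)cc2Br)cc1
F6 | step 12 | (E)-2-[3,4-bis(tert-butyldimethylsilyloxy)phenyl]ethenylboronic acid pinacol ester | CC(C)(C)[Si](C)(C)Oc1ccc(/C=C/B2OC(C)(C)C(C)(C)O2)cc1O[Si](C)(C)C(C)(C)C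
A1 | alternative 1 | penta-silyl ether of the target (O3, O7, O4' of ring B and both catechol oxygens silylated, ring D hydroxyls free) | CC(C)(C)[Si](C)(C)Oc1ccc([C@H]2Oc3cc(O[Si](C)(C)C(C)(C)C)ccc3[C@@H](c3c(O)cc(O)cc3/C=C/c3ccc(O[Si](C)(C)C(C)(C)C)c(O[Si](C)(C)C(C)(C)C)c3)[C@@H]2O[Si](C)(C)C(C)(C)C)cc1
A2 | alternative 1 | silylated flavan-4-yl cinnamoyl triketone (C4–CH2–CO–CH2–CO–CH2–CO–CH=CH–aryl) | CC(C)(C)[Si](C)(C)Oc1ccc([C@H]2Oc3cc(O[Si](C)(C)C(C)(C)C)ccc3[C@@H](CC(=O)CC(=O)CC(=O)/C=C/c3ccc(O[Si](C)(C)C(C)(C)C)c(O[Si](C)(C)C(C)(C)C)c3)[C@@H]2O[Si](C)(C)C(C)(C)C)cc1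
A3 | alternative 2 | silylated 2,4-diaryl-4H-chromene with ring D bromide, C4 configured as in the target | CC(C)(C)[Si](C)(C)Oc1ccc(C2=C[C@H](c3c(O[Si](C)(C)C(C)(C)C)cc(O[Si](C)(C)C(C)(C)C)cc3Br)c3ccc(O[Si](C)(C)C(C)(C)C)cc3O2)cc1
A4 | alternative 2 | 2-(1-arylallyl)-5-silyloxyphenyl 4-silyloxybenzoate (aryl ester with C4 vinyl group) | C=C[C@H](c1c(O[Si](C)(C)C(C)(C)C)cc(O[Si](C)(C)C(C)(C)C)cc1Br)c1ccc(O[Si](C)(C)C(C)(C)C)cc1OC(=O)c1ccc(O[Si](C)(C)C(C)(C)C)cc1
A5 | alternative 3 | all-trans 3-(pinacolboryl)-2,4-diarylchroman with ring D bromide | CC(C)(C)[Si](C)(C)Oc1ccc([C@H]2Oc3cc(O[Si](C)(C)C(C)(C)C)ccc3[C@@H](c3c(O[Si](C)(C)C(C)(C)C)cc(O[Si](C)(C)C(C)(C)C)cc3Br)[C@@H]2B2OC(C)(C)C(C)(C)O2)cc1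
A6 | alternative 3 | ring A–ring D ortho-hydroxy diaryl carbinol | OC(c1ccc(O[Si](C)(C)C(C)(C)C)cc1O)c1c(O[Si](C)(C)C(C)(C)C)cc(O[Si](C)(C)C(C)(C)C)cc1Br
A7 | alternative 3 | (E)-2-[4-(tert-butyldimethylsilyloxy)phenyl]ethenylboronic acid pinacol ester | CC(C)(C)[Si](C)(C)Oc1ccc(/C=C/B2OC(C)(C)C(C)(C)O2)cc1
A8 | alternative 3 | ortho-quinone methide derived from A6 | CC(C)(C)[Si](C)(C)OC1=CC(=O)C(=Cc2c(O[Si](C)(C)C(C)(C)C)cc(O[Si](C)(C)C(C)(C)C)cc2Br)C=C1
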